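One pair, two exits.

substrate 0.40 M; solid reagent 1.50 equiv; time 4.0 min

- amount of target at 4.0 min, in percent of the substrate charged
- concentration of coupling partner in solution at 4.0 min, in percent of saturation

- given per volume of solution although it is solid: solid reagent
- at the start none of the solid reagent is in solution
- run time (flask): 4.0 min

    substrate ⇌ tight pair (K1 = 0.088, k1 = 6.6 × 10⁻⁴ s⁻¹)
    tight pair ⇌ loose pair (K2 = 0.12, k2 = 0.52 s⁻¹)
    coupling partner + tight pair → target (k3 = 0.44 L mol⁻¹ s⁻¹)
    coupling partner + loose pair → isomer of the product (k4 = 5.1 L mol⁻¹ s⁻¹)
    solid reagent ⇌ coupling partner, rate k5*(cs5 - [coupling partner]) while solid is left; crystals form when [coupling partner] > cs5 (cs5 = 0.23 M, k5 = 8.4 × 10⁻⁴ s⁻¹)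

The substrate opens to the tight pair slowly, with a forward half-life of 18 min, so the flask is a slow feed of pairs. But the pairs themselves change fast. A loose pair goes back at 4.33 s⁻¹, while in a solution at the full 0.23 M it couples at 1.17 s⁻¹, so returning is faster. A tight pair passes on at 0.52 s⁻¹ and couples at 0.101 s⁻¹ at most, so passing on is faster too.

So a pair changes form more often than it couples, and the exit it takes goes roughly by weight, which is the Curtin–Hammett case. The tight exit weighs 0.44 L mol⁻¹ s⁻¹. The loose exit weighs 5.1 L mol⁻¹ s⁻¹ times the 0.12 loose pairs per tight pair. The target share, the chance that a coupling pair leaves as target, is the tight weight over the sum of both, 41.8%. Each exit takes one coupling partner, so with the pairs at that ratio its concentration cancels.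

The solid can deliver 11.6% of the charge by 4.0 min into a solution kept empty, so this reckoning by hand ends at a rough upper estimate: that delivery times the target share, 4.85% of target. It gives no amount below that.

The forecast says 3.1% (2.7% to 3.5%) for target and 6.3% (5.5% to 7.2%) for saturation, holding that “the fast-equilibrating pairs split the flux”.

The flask gives 3.12% of target and 6.34% of saturation. Beside that target, the flask holds 4.28% of isomer of the product at 4.00 min, and the target share turns this isomer into 3.07% of target. The neighbour charged with 1.0 M of substrate holds 2.39% of isomer at 4.00 min, which the same share turns into 1.72% of target, and that neighbour holds 1.73%.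

The numbers stand for no real mixture.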